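**Retrosynthetic overview**

- The strategy rests on ring A, the central resorcinol: C1 carries the 3-hydroxyphenethyl chain, C2 and C6 the 4-hydroxybenzyl groups, C3 and C5 the hydroxyls, and C4 is CH. Read as a folded polyketide, C2–C6 with the two ArCH2 arms is a symmetric 1,7-diarylheptane-3,5-dione, and C1 with its two-carbon arm is a 3-oxygenated cinnamoyl unit.
- First disconnection: the C1–C6 bond of ring A, by aldol condensation and aromatization of an open-chain styryl 1,3,5-triketone. The stilbene and all benzyl ethers are taken off in a final hydrogenation.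
- Second disconnection: the C1–C2 bond, by acylation of the diketone dianion with a cinnamic Weinreb amide. The diketone comes from acetylacetone and two molecules of 4-benzyloxybenzaldehyde, the amide from 3-benzyloxybenzaldehyde.
- Ring order: the three outer benzene rings are bought; ring A is the only ring made and closes in the second-to-last step.

Key step: step 5

Remark: the target is achiral, so no stereocenter has to be set. β-Dicarbonyl compounds are drawn as keto tautomers, and the boron chelates of step 1 are formulated in their simplest form as dibutoxyboron chelates.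

**Route**

Step 1
Reactants: 1 acetylacetone (pentane-2,4-dione); 2 4-benzyloxybenzaldehyde (2 equiv)
Product: 5 (1E,6E)-1,7-bis(4-benzyloxyphenyl)hepta-1,6-diene-3,5-dione, via acetylacetone boron chelate 3 (not isolated), via curcuminoid boron chelate 4 (not isolated)
Conditions: B2O3, EtOAc, 75 °C; then 2, B(OBu)3, n-BuNH2 (cat., slow addition), 75 °C; then 0.4 M HCl, 60 °C
Reagents that add atoms: none
Why: Boron chelation of the 1,3-diketone blocks Knoevenagel reaction at the central carbon, so the amine-catalysed aldol condensation takes place at both methyl groups (two-directional curcuminoid synthesis); tributyl borate takes up the water, dilute acid hydrolyses chelate 4, and the conjugated alkenes form as the E isomers.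

Step 2
Reactants: 5 (1E,6E)-1,7-bis(4-benzyloxyphenyl)hepta-1,6-diene-3,5-dione
Product: 6 1,7-bis(4-benzyloxyphenyl)heptane-3,5-dione
Conditions: H2 (1 atm), 10% Pd/C, Ph2S (cat.), THF–EtOAc, rt
Reagents that add atoms: none
Why: Chemoselective catalytic hydrogenation: Pd/C poisoned with diphenyl sulfide still saturates the two enone C=C bonds but should no longer hydrogenolyse aryl benzyl ethers or reduce the ketones.

Step 3
Reactants: 7 3-benzyloxybenzaldehyde; 8 diethyl [2-(methoxy(methyl)amino)-2-oxoethyl]phosphonate
Product: 9 (E)-3-(3-benzyloxyphenyl)-N-methoxy-N-methylprop-2-enamide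
Conditions: NaH, THF, 0 °C → rt
Reagents that add atoms: none
Why: Horner–Wadsworth–Emmons olefination with a stabilized phosphonate anion, which should give the E-configured unsaturated Weinreb amide.

Step 4
Reactants: 6 1,7-bis(4-benzyloxyphenyl)heptane-3,5-dione; 9 (E)-3-(3-benzyloxyphenyl)-N-methoxy-N-methylprop-2-enamide
Product: 12 (E)-1-(3-benzyloxyphenyl)-4-(4-benzyloxybenzyl)-9-(4-benzyloxyphenyl)non-1-ene-3,5,7-trione, via dilithium dianion 10 (not isolated), via tetrahedral lithium adduct 11 (not isolated)
Conditions: LiN(iPr)2 (2.2 equiv), THF, −78 → 0 °C; 9, −78 → −20 °C; AcOH, −78 °C, then pH 7 phosphate buffer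
Reagents that add atoms: none
Why: Acylation of a β-diketone dianion at its terminal, more nucleophilic carbon by a Weinreb amide: the symmetry of 6 makes the two terminal sites identical, the hard lithium dianion should add 1,2 to the unsaturated amide, and chelated adduct 11 survives until the mild quench, so the acidic triketone neither protonates unreacted dianion nor reacts further; the new stereocenter next to the styryl ketone is enolizable, is left uncontrolled and disappears in step 5.

Step 5
Reactants: 12 (E)-1-(3-benzyloxyphenyl)-4-(4-benzyloxybenzyl)-9-(4-benzyloxyphenyl)non-1-ene-3,5,7-trione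
Product: 14 4,6-bis(4-benzyloxybenzyl)-5-[(E)-2-(3-benzyloxyphenyl)ethenyl]benzene-1,3-diol, via cyclic aldol 13 (not isolated)
Conditions: KOH, H2O–MeOH–THF (degassed), Ar, rt → 50 °C; then AcOH to pH 5
Reagents that add atoms: none
Why: In ring-A numbering (C1 is the styryl ketone carbon of 12), hydroxide equilibrates the enolates of the triketone, the C6 enolate adds to the C1 carbonyl to form the C6–C1 bond, and aldolate 13 loses water by E1cB elimination to a cyclohexenedione that tautomerizes irreversibly to the resorcinol. The closest known reactions are the base-induced cyclization of heptane-2,4,6-trione to orcinol and the biomimetic aldol closure of cinnamoyl polyketones to pinosylvin-type stilbenes. Ring A closes in a 6-(enolendo)-exo-trig mode. No stereocenter results, because the three sp3 ring carbons of 13 all become aromatic. The step needs C-attack of C6 at C1 in preference to O-cyclization to a 4-pyranone, oxa-Michael closure and 6-endo Michael addition of C4 to the styryl β-carbon; these alternatives are reversible in aqueous base whereas aromatization is not, C6 is the only terminal carbon with acidic hydrogens because the other terminus is the sp2 styryl carbon, and the benzyl group on C2 keeps the C1 carbonyl outside the most stable enolate (C3–C4–C5), so it stays electrophilic.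

Step 6
Reactants: 14 4,6-bis(4-benzyloxybenzyl)-5-[(E)-2-(3-benzyloxyphenyl)ethenyl]benzene-1,3-diol
Product: 15 shanciguol, 4,6-bis(4-hydroxybenzyl)-5-[2-(3-hydroxyphenyl)ethyl]benzene-1,3-diol
Conditions: H2 (1–3 atm), 10% Pd/C, EtOAc–MeOH, rt
Reagents that add atoms: none
Why: Heterogeneous catalytic hydrogenation saturates the stilbene double bond to the bibenzyl and hydrogenolyses the three aryl benzyl ethers in one operation; no other reducible group is present.

**Compound list**

1 | acetylacetone (pentane-2,4-dione) | CC(=O)CC(C)=O | starting material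
2 | 4-benzyloxybenzaldehyde | O=Cc1ccc(OCc2ccccc2)cc1 | starting material
3 | acetylacetone boron chelate (2,2-dibutoxy-4,6-dimethyl-1,3,2-dioxaborinine form) | CC1=CC(C)=[O+][B-](OCCCC)(OCCCC)O1 | intermediate
4 | curcuminoid boron chelate (dibutoxyboron chelate of 5) | CCCCO[B-]1(OCCCC)OC(/C=C/c2ccc(OCc3ccccc3)cc2)=CC(/C=C/c2ccc(OCc3ccccc3)cc2)=[O+]1 | intermediate
5 | (1E,6E)-1,7-bis(4-benzyloxyphenyl)hepta-1,6-diene-3,5-dione | O=C(/C=C/c1ccc(OCc2ccccc2)cc1)CC(=O)/C=C/c1ccc(OCc2ccccc2)cc1 | intermediate
6 | 1,7-bis(4-benzyloxyphenyl)heptane-3,5-dione | O=C(CCc1ccc(OCc2ccccc2)cc1)CC(=O)CCc1ccc(OCc2ccccc2)cc1 | intermediate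
7 | 3-benzyloxybenzaldehyde | O=Cc1cccc(OCc2ccccc2)c1 | starting material
8 | diethyl [2-(methoxy(methyl)amino)-2-oxoethyl]phosphonate | CCOP(=O)(CC(=O)N(C)OC)OCC | starting material
9 | (E)-3-(3-benzyloxyphenyl)-N-methoxy-N-methylprop-2-enamide | CON(C)C(=O)/C=C/c1cccc(OCc2ccccc2)c1 | intermediate
10 | dilithium dianion (dienediolate) of 6 | [Li]OC(=CCc1ccc(OCc2ccccc2)cc1)C=C(O[Li])CCc1ccc(OCc2ccccc2)cc1 | intermediate
11 | tetrahedral lithium adduct of 10 and 9 | CON(C)C(O[Li])(/C=C/c1cccc(OCc2ccccc2)c1)C(Cc1ccc(OCc2ccccc2)cc1)C(=O)C=C(O[Li])CCc1ccc(OCc2ccccc2)cc1 | intermediate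
12 | (E)-1-(3-benzyloxyphenyl)-4-(4-benzyloxybenzyl)-9-(4-benzyloxyphenyl)non-1-ene-3,5,7-trione (configuration at C4 undefined) | O=C(/C=C/c1cccc(OCc2ccccc2)c1)C(Cc1ccc(OCc2ccccc2)cc1)C(=O)CC(=O)CCc1ccc(OCc2ccccc2)cc1 | intermediate
13 | 4,6-bis(4-benzyloxybenzyl)-5-hydroxy-5-[(E)-2-(3-benzyloxyphenyl)ethenyl]cyclohexane-1,3-dione (mixture of diastereomers) | OC1(/C=C/c2cccc(OCc3ccccc3)c2)C(Cc2ccc(OCc3ccccc3)cc2)C(=O)CC(=O)C1Cc1ccc(OCc2ccccc2)cc1 | intermediate
14 | 4,6-bis(4-benzyloxybenzyl)-5-[(E)-2-(3-benzyloxyphenyl)ethenyl]benzene-1,3-diol | Oc1cc(O)c(Cc2ccc(OCc3ccccc3)cc2)c(/C=C/c2cccc(OCc3ccccc3)c2)c1Cc1ccc(OCc2ccccc2)cc1 | intermediate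
15 | shanciguol, 4,6-bis(4-hydroxybenzyl)-5-[2-(3-hydroxyphenyl)ethyl]benzene-1,3-diol | Oc1ccc(Cc2c(O)cc(O)c(Cc3ccc(O)cc3)c2CCc2cccc(O)c2)cc1 | target

**Step count**

Total step count: 6 steps.
Longest linear sequence: 5 steps (steps 1, 2, 4, 5 and 6, from acetylacetone); step 3 supplies the side branch.

**Steps most likely to fail**

1. Step 5 (ring-A aldol aromatization). The congested C6-to-C1 aldol may be outrun by closure through oxygen (pyranone formation), by Michael closure of C4 onto the styryl group, or by hydroxide-induced retro-Claisen fragmentation of the triketone. The fallback gives up the annulation and builds the pentasubstituted arene by cross-coupling; it sets out from aldehyde 7 and comes back to the route at target 15. Bought 3,5-bis(benzyloxy)benzyl bromide and P(OEt)3 (neat, 130 °C, Michaelis–Arbuzov reaction) would give diethyl [3,5-bis(benzyloxy)benzyl]phosphonate F1. Horner–Wadsworth–Emmons reaction of this phosphonate with 7 (NaH, THF) would give (E)-3,3',5-tris(benzyloxy)stilbene F2. Alkene-selective hydrogenation as in step 2 (H2, Pd/C, Ph2S) would give 1,3-bis(benzyloxy)-5-[2-(3-benzyloxyphenyl)ethyl]benzene F3. NBS (2 equiv, MeCN, 0 °C) should brominate the two positions that are para to one ether oxygen and ortho to the chain, since the position between the two ethers is the most hindered and the 3-benzyloxyphenyl ring is only singly activated; this would give 1,5-bis(benzyloxy)-2,4-dibromo-3-[2-(3-benzyloxyphenyl)ethyl]benzene F4. Twofold Negishi coupling with (4-benzyloxybenzyl)zinc chloride F5 (from bought 4-benzyloxybenzyl chloride, Zn dust, LiCl, THF) under Pd(OAc)2/SPhos in THF at 60 °C would give penta-O-benzyl shanciguol F6. Hydrogenolysis (H2, Pd/C) of its five benzyl ethers would then give 15.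

2. Step 4 (dianion acylation). Conjugate addition of the dianion to the cinnamoyl acceptor may compete with acylation, dianion formation may be incomplete, or the triketone may cyclize during isolation. The fallback replaces the acyl transfer by an aldol addition followed by oxidation; it sets out from amide 9 and diketone 6 and comes back to the route at triketone 12. Reduction of 9 with iBu2AlH (THF, −78 °C) would give (E)-3-(3-benzyloxyphenyl)prop-2-enal F7. Dianion 10, generated from 6 as in step 4, should add 1,2 to this aldehyde at −78 °C and give (E)-1-(3-benzyloxyphenyl)-4-(4-benzyloxybenzyl)-3-hydroxy-9-(4-benzyloxyphenyl)non-1-ene-5,7-dione F8 as a mixture of diastereomers. MnO2 in CH2Cl2 should oxidize the allylic carbinol selectively to 12.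

3. Step 2 (alkene-selective hydrogenation). Partial hydrogenolysis of the aryl benzyl ethers, or incomplete saturation of the poorly soluble dienedione, may erode the material. The fallback avoids hydrogenation by making the saturated chain through two successive dianion alkylations; it sets out from acetylacetone 1 and comes back to the route at diketone 6. The dianion of 1 (LiN(iPr)2, 2 equiv, THF, 0 °C) would be alkylated at a methyl carbon with bought 4-benzyloxybenzyl chloride to give 6-(4-benzyloxyphenyl)hexane-2,4-dione F9. A second dianion, formed by kinetic deprotonation of the remaining methyl group, would be alkylated with the same chloride to give 6.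

**Further compounds**

F1 | step 5 | diethyl [3,5-bis(benzyloxy)benzyl]phosphonate | CCOP(=O)(Cc1cc(OCc2ccccc2)cc(OCc2ccccc2)c1)OCC
F2 | step 5 | (E)-3,3',5-tris(benzyloxy)stilbene | c1ccc(COc2cccc(/C=C/c3cc(OCc4ccccc4)cc(OCc4ccccc4)c3)c2)cc1
F3 | step 5 | 1,3-bis(benzyloxy)-5-[2-(3-benzyloxyphenyl)ethyl]benzene | c1ccc(COc2cccc(CCc3cc(OCc4ccccc4)cc(OCc4ccccc4)c3)c2)cc1
F4 | step 5 | 1,5-bis(benzyloxy)-2,4-dibromo-3-[2-(3-benzyloxyphenyl)ethyl]benzene | Brc1c(OCc2ccccc2)cc(OCc2ccccc2)c(Br)c1CCc1cccc(OCc2ccccc2)c1
F5 | step 5 | (4-benzyloxybenzyl)zinc chloride | Cl[Zn]Cc1ccc(OCc2ccccc2)cc1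
F6 | step 5 | penta-O-benzyl shanciguol | c1ccc(COc2ccc(Cc3c(OCc4ccccc4)cc(OCc4ccccc4)c(Cc4ccc(OCc5ccccc5)cc4)c3CCc3cccc(OCc4ccccc4)c3)cc2)cc1
F7 | step 4 | (E)-3-(3-benzyloxyphenyl)prop-2-enal | O=C/C=C/c1cccc(OCc2ccccc2)c1
F8 | step 4 | (E)-1-(3-benzyloxyphenyl)-4-(4-benzyloxybenzyl)-3-hydroxy-9-(4-benzyloxyphenyl)non-1-ene-5,7-dione (mixture of diastereomers) | OC(/C=C/c1cccc(OCc2ccccc2)c1)C(Cc1ccc(OCc2ccccc2)cc1)C(=O)CC(=O)CCc1ccc(OCc2ccccc2)cc1
F9 | step 2 | 6-(4-benzyloxyphenyl)hexane-2,4-dione | CC(=O)CC(=O)CCc1ccc(OCc2ccccc2)cc1
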